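The ochre run gives the rate from which midnight is reckoned here.

| flask | starting material | free catalyst | impurity | temperature | remark | time |
|---|---|---|---|---|---|---|
| ochre | 0.90 M | 170 mM | 89 mM | 70 °C | run made earlier |  |
| midnight | 1.8 M | 170 mM | 89 mM | 70 °C |  | 80 min |
| dawn | 1.8 M | 170 mM | 89 mM | 50 °C |  | 80 min |

ochre run (percent of the starting material charged): time / min: target / % = 3.00: 1.5; 6.00: 4.0; 10.0: 7.5; 15.0: 11.8; 20.0: 15.8; 25.0: 19.9

(readings scatter by 0.3 percentage points)

- the earlier runs do not show what temperature does; that part of a forecast is a guess

- the best flask by amount of target, in percent of the starting material charged; "all alike" if 1.5 percentage points covers them all (midnight / dawn / all alike)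
- amount of target at the end, in percent of the starting material charged, midnight
- amount of target at the end, in percent of the starting material charged, dawn

1. How fast. Ochre's target climbs from 4.0% at 6.00 min to 19.9% at 25.0 min. On its charge, that makes the flat rate, the amount of target made per litre each minute (an apparent zero-order rate): 7.53 mM/min, as a reading.

2. What slows it. Ochre's rate goes from 7.80 mM/min before 15.0 min to 7.29 mM/min after it, a factor of 0.935, read through a scatter of 0.3 percentage points per reading.

3. The larger charge. Midnight starts with twice ochre's starting material. This reckoning sets the factor for that at 1, a judgement resting on ochre's small slowing.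

4. The accumulated slowing. At the flat rate, midnight uses 602 mM in 80 min, and what remains is more than ochre's whole charge. Ochre's slowing therefore gives midnight a factor of 1 again, and the end stands at 33.5%. Past 25.0 min the readings show nothing.

5. Dawn. The temperature factor is a guess, and this reckoning adds no number of its own.

The forecast names midnight: 34% for midnight (27% to 39%), slightly above this reckoning, and 9.5% for dawn (5% to 17%). Its ground for midnight: “Doubling the starting material should therefore barely change the absolute rate”.

The simulation gives midnight, with 36.0% for midnight and 5.88% for dawn.

    catalyst intermediate B → free catalyst + target (k = 0.350 /min, Ea = 88.0 kJ/mol)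
    starting material + free catalyst → catalyst intermediate A (k = 0.850 /M/min, Ea = 78.0 kJ/mol)
    catalyst intermediate A ⇌ catalyst intermediate B (K = 0.750, k = 0.340 /min, Ea = 99.0 kJ/mol, ΔH = −29.0 kJ/mol)
    2 starting material → self-condensation product (k = 4.30 × 10⁻⁴ /M/min, Ea = 98.0 kJ/mol)
    free catalyst + impurity → spent catalyst (k = 14.0 /M/min, Ea = 56.0 kJ/mol)
    (constants at 70 °C)

Midnight's mean rate is 8.09 mM/min, above the flat rate. Midnight has not come to rest at 80.0 min: 53.3% of its starting material stands, which the flat rate clears in 127 min. At 800 min, midnight's target reaches 91.3%, its starting material 0%, and its free catalyst rises from 5.36% to 47.6% of the catalyst charged, while spent catalyst stays at 52.4%. The neighbour of midnight charged with 0.45 M has a flat-rate clearing time of 59.8 min, yet at 80.0 min it holds 85.2% target and still 8.69% starting material.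

The numbers in the tables were computed with constants of no real substance, noise included.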